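**Retrosynthetic overview**
- Target ⇒ 2,4-dihydroxy-6-methoxybenzophenone + 2 prenyl bromide. The two aryl–prenyl bonds are made last, so no alkene is exposed to the aryne or to acid.
- Key disconnection: the C(=O)–phenyl bond rather than the C(=O)–phloroglucinol bond. The aldehyde carbon of a 2,4,6-trioxygenated benzaldehyde acts as an acyl anion (NHC Breslow intermediate) and attacks benzyne as the electrophilic phenyl partner.
- The aldehyde comes from commercial 2,4-dihydroxy-6-methoxybenzaldehyde, which already carries the single O-methyl group in the right place. Its two phenols are masked as MOM ethers for the aryne step.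
- No ring is built; both benzene rings are bought intact. Order: protect → ketone C–C bond → deprotect → double C-prenylation.

**Assumptions**
- The target has no stereocentre and no stereogenic double bond, so it is achiral and needs no stereocontrol.
- Compound 1 is taken as a catalogue compound.
- The step 2 catalyst (not numbered, used catalytically) is 3-mesityl-5,6,7,8-tetrahydro-4H-cyclohepta[d]thiazol-3-ium perchlorate, Cc1cc(C)c(c(C)c1)-[n+]1csc2CCCCCc12.[O-]Cl(=O)(=O)=O.

**Step 1**
Reactants: 1 2,4-dihydroxy-6-methoxybenzaldehyde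
Product: 2 2-methoxy-4,6-bis(methoxymethoxy)benzaldehyde
Conditions: NaH (2.5 equiv), MOMCl (2.5 equiv), DMF, 0 °C → rt
Reagents that add atoms: chloromethyl methyl ether (MOMCl), COCCl
Why: Williamson-type O-alkylation (MOM ether formation); NaH deprotonates both phenols, including the hydrogen-bonded ortho-OH, and each phenoxide displaces chloride from MOMCl, with no stereocentre formed.

**Step 2**
Reactants: 2 2-methoxy-4,6-bis(methoxymethoxy)benzaldehyde; 3 2-(trimethylsilyl)phenyl trifluoromethanesulfonate (1.5 equiv)
Product: 6 [2-methoxy-4,6-bis(methoxymethoxy)phenyl](phenyl)methanone, via benzyne 4 (not isolated), via Breslow intermediate 5 (not isolated)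
Conditions: N-mesityl thiazolium perchlorate precatalyst (15 mol %), K2CO3 (30 mol %), KF (3 equiv), 18-crown-6 (3 equiv), THF, 25 °C
Reagents that add atoms: none
Why: NHC-catalysed hydroacylation of an aryne; the small thiazol-2-ylidene adds to the aldehyde to give the Breslow intermediate (acyl anion equivalent), whose carbon attacks electrophilic benzyne released slowly from 3 by fluoride, and proton transfer with loss of the carbene gives the ketone; the reaction type is known for aryl aldehydes, but a di-ortho-alkoxy aldehyde is at the edge of its scope, and no stereocentre is formed.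

**Step 3**
Reactants: 6 [2-methoxy-4,6-bis(methoxymethoxy)phenyl](phenyl)methanone
Product: 7 (2,4-dihydroxy-6-methoxyphenyl)(phenyl)methanone
Conditions: HCl (1.25 M in MeOH), 40 °C
Reagents that add atoms: none
Why: Acid-catalysed acetal solvolysis (transacetalisation of the MOM ethers to methanol); the aryl methyl ether and the diaryl ketone are inert under these conditions.

**Step 4**
Reactants: 7 (2,4-dihydroxy-6-methoxyphenyl)(phenyl)methanone
Product: 8 [2,4-dihydroxy-6-methoxy-3,5-bis(3-methylbut-2-en-1-yl)phenyl](phenyl)methanone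
Conditions: prenyl bromide (2.3 equiv), 10 % aq. KOH, 0 °C → rt; then 1 M HCl work-up
Reagents that add atoms: prenyl bromide (1-bromo-3-methylbut-2-ene), CC(C)=CCBr
Why: C-alkylation of an ambident acylphloroglucinol-type phenoxide (double C-prenylation); water hydrogen-bonds the phenoxide oxygens and favours attack through carbon, and C3 and C5 are the only free ring positions, each ortho or para to both phenoxide oxygens, so both mono-prenyl intermediates converge on the same product.

**Compound list**
1 | 2,4-dihydroxy-6-methoxybenzaldehyde | COc1cc(O)cc(O)c1C=O | starting material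
2 | 2-methoxy-4,6-bis(methoxymethoxy)benzaldehyde | COc1cc(OCOC)cc(OCOC)c1C=O | intermediate
3 | 2-(trimethylsilyl)phenyl trifluoromethanesulfonate | C[Si](C)(C)c1ccccc1OS(=O)(=O)C(F)(F)F | starting material
4 | benzyne (1,2-didehydrobenzene) | C1=CC=CC#C1 | intermediate
5 | Breslow intermediate: 2-{hydroxy[2-methoxy-4,6-bis(methoxymethoxy)phenyl]methylidene}-3-mesityl-2,3,5,6,7,8-hexahydro-4H-cyclohepta[d]thiazole | COc1cc(OCOC)cc(OCOC)c1C(O)=C1SC2=C(CCCCC2)N1c1c(C)cc(C)cc1C | intermediate
6 | [2-methoxy-4,6-bis(methoxymethoxy)phenyl](phenyl)methanone | COc1cc(OCOC)cc(OCOC)c1C(=O)c1ccccc1 | intermediate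
7 | (2,4-dihydroxy-6-methoxyphenyl)(phenyl)methanone | COc1cc(O)cc(O)c1C(=O)c1ccccc1 | intermediate
8 | [2,4-dihydroxy-6-methoxy-3,5-bis(3-methylbut-2-en-1-yl)phenyl](phenyl)methanone | COc1c(CC=C(C)C)c(O)c(CC=C(C)C)c(O)c1C(=O)c1ccccc1 | target

**Totals**
Total step count: 4. Longest linear sequence: 4.

**Steps most likely to fail, with fallbacks**

Step 2 (most likely). The aldehyde is flanked by two alkoxy groups and is electron-rich, so Breslow intermediate formation may be too slow to compete with capture of benzyne by the carbene or by fluoride. The fallback sets out from 2 and comes back at 7, using a preformed stoichiometric acyl anion equivalent and palladium in place of the carbene and the aryne. Condensing 2 with tert-butylhydrazine hydrochloride (NaOAc, EtOH, rt) gives 1-tert-butyl-2-{(E)-[2-methoxy-4,6-bis(methoxymethoxy)phenyl]methylidene}hydrazine F1. Pd-catalysed C-arylation of its aza-allyl anion with bromobenzene (Pd2(dba)3, bulky phosphine, NaOtBu, toluene, 80 °C) gives the transient (E)-1-tert-butyl-2-{[2-methoxy-4,6-bis(methoxymethoxy)phenyl](phenyl)methyl}diazene F2. This tautomerises in the flask to 1-tert-butyl-2-{[2-methoxy-4,6-bis(methoxymethoxy)phenyl](phenyl)methylidene}hydrazine F3. HCl in aqueous MeOH at 60 °C then hydrolyses the hydrazone and removes both MOM groups, rejoining the route at 7.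

Step 4. Direct C-prenylation can lose material to O-prenylation, geminal dialkylation at C3 and incomplete reaction. The fallback sets out from 6 and comes back at 8, replacing phenoxide alkylation by halogenation and cross-coupling. NBS (2.1 equiv, MeCN, 0 °C → rt) brominates both free ring positions of 6 to give [3,5-dibromo-2-methoxy-4,6-bis(methoxymethoxy)phenyl](phenyl)methanone F4. Double Stille coupling with tributyl(3-methylbut-2-en-1-yl)stannane (Pd(PPh3)4, DMF, 100 °C) gives [2-methoxy-4,6-bis(methoxymethoxy)-3,5-bis(3-methylbut-2-en-1-yl)phenyl](phenyl)methanone F5. Brief HCl/MeOH at rt, stopped before chroman formation, removes the MOM groups and gives 8.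

Step 1. Alkylation of the hydrogen-bonded 2-OH next to the aldehyde may stall at the mono-MOM ether, and two ortho acetal groups add bulk for step 2. The fallback sets out from 1 and comes back at 7, using benzyl ethers removed by hydrogenolysis instead of acid-labile acetals. BnBr and K2CO3 in DMF at 60 °C give 2,4-bis(benzyloxy)-6-methoxybenzaldehyde F6. The same thiazolylidene-catalysed hydroacylation of benzyne 4 (from 3, KF, 18-crown-6, THF) proceeds through 2-{[2,4-bis(benzyloxy)-6-methoxyphenyl](hydroxy)methylidene}-3-mesityl-2,3,5,6,7,8-hexahydro-4H-cyclohepta[d]thiazole F7 to [2,4-bis(benzyloxy)-6-methoxyphenyl](phenyl)methanone F8. Hydrogenolysis (H2 1 atm, Pd/C, EtOAc, rt, stopped after two equivalents of H2) gives 7.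

**Further compounds**
F1 | step 2 | 1-tert-butyl-2-{(E)-[2-methoxy-4,6-bis(methoxymethoxy)phenyl]methylidene}hydrazine | COc1cc(OCOC)cc(OCOC)c1/C=N/NC(C)(C)C
F2 | step 2 | (E)-1-tert-butyl-2-{[2-methoxy-4,6-bis(methoxymethoxy)phenyl](phenyl)methyl}diazene (racemic, transient) | COc1cc(OCOC)cc(OCOC)c1C(/N=N/C(C)(C)C)c1ccccc1
F3 | step 2 | 1-tert-butyl-2-{[2-methoxy-4,6-bis(methoxymethoxy)phenyl](phenyl)methylidene}hydrazine | COc1cc(OCOC)cc(OCOC)c1C(=NNC(C)(C)C)c1ccccc1
F4 | step 4 | [3,5-dibromo-2-methoxy-4,6-bis(methoxymethoxy)phenyl](phenyl)methanone | COc1c(Br)c(OCOC)c(Br)c(OCOC)c1C(=O)c1ccccc1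
F5 | step 4 | [2-methoxy-4,6-bis(methoxymethoxy)-3,5-bis(3-methylbut-2-en-1-yl)phenyl](phenyl)methanone | COc1c(CC=C(C)C)c(OCOC)c(CC=C(C)C)c(OCOC)c1C(=O)c1ccccc1
F6 | step 1 | 2,4-bis(benzyloxy)-6-methoxybenzaldehyde | COc1cc(OCc2ccccc2)cc(OCc2ccccc2)c1C=O
F7 | step 1 | 2-{[2,4-bis(benzyloxy)-6-methoxyphenyl](hydroxy)methylidene}-3-mesityl-2,3,5,6,7,8-hexahydro-4H-cyclohepta[d]thiazole (Breslow intermediate of F6) | OC(c1c(OC)cc(OCc2ccccc2)cc1OCc1ccccc1)=C1SC2=C(CCCCC2)N1c1c(C)cc(C)cc1C
F8 | step 1 | [2,4-bis(benzyloxy)-6-methoxyphenyl](phenyl)methanone | COc1cc(OCc2ccccc2)cc(OCc2ccccc2)c1C(=O)c1ccccc1
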